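The pyranone ring C of the flavanone half is read as a cycloadduct. O1 and C4 are neighbouring substituents on phloroglucinol ring A, and the C2–C3 bond holds its two aryl groups trans, as an E-alkene would deliver them. With C4 taken back to CH2, cleavage of O1–C2 and C3–C4 leaves two pieces. One is a ring A salicyl alcohol (ortho-quinone methide source). The other is an E-stilbene with a free 4-hydroxyphenyl end and an acetoxyaryl end already bearing the finished flavone. A single chiral phosphoric acid-catalysed oxa-(4+2) cycloaddition unites the halves, closes ring C and sets C2 and C3. C4 oxidation and one acidic global deprotection finish the synthesis.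

Key step: step 11

Assumption: the TRIP antipode that gives the (2S,3R) adduct is the one used; the sense of induction has to be read from the first run, and both antipodes are equally available.

Protecting-group logic:
- All phenols of the flavone half are acetates, and so is the ring B phenol after the key step. The acetates switch off the donor power of the ring on C3, make C2–H and C3–H poor hydride donors towards DDQ, and fall in acid.
- Ring A carries MOM ethers, which keep it electron-rich for the ionisation in step 11 and the hydride abstraction in step 13.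
- No base touches the molecule once the flavanone exists.

Step 1
Reactants: 1 2',6'-dihydroxy-4'-methoxyacetophenone
Product: 2 2'-hydroxy-4'-methoxy-6'-(methoxymethoxy)acetophenone
Conditions: MOMCl (1.1 equiv), iPr2NEt, CH2Cl2, 0 °C → rt
Reagents that add atoms: chloromethyl methyl ether (MOMCl), COCCl
Why: Williamson-type O-alkylation of two equivalent phenols; after the first alkylation the remaining OH is locked in a hydrogen bond to the ketone, so an amine base stops at the mono-ether and keeps the 2'-OH needed for ring closure.

Step 2
Reactants: 3 4-hydroxy-3-iodobenzaldehyde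
Product: 4 3-iodo-4-(methoxymethoxy)benzaldehyde
Conditions: MOMCl (1.3 equiv), iPr2NEt, CH2Cl2, 0 °C → rt
Reagents that add atoms: chloromethyl methyl ether (MOMCl), COCCl
Why: The same O-alkylation masks the acidic para-phenol, whose phenoxide would otherwise deactivate the aldehyde under the hydroxide conditions of step 3.

Step 3
Reactants: 2 2'-hydroxy-4'-methoxy-6'-(methoxymethoxy)acetophenone; 4 3-iodo-4-(methoxymethoxy)benzaldehyde
Product: 5 (E)-1-[2-hydroxy-4-methoxy-6-(methoxymethoxy)phenyl]-3-[3-iodo-4-(methoxymethoxy)phenyl]prop-2-en-1-one
Conditions: KOH (50 % aq), EtOH, rt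
Reagents that add atoms: none
Why: Claisen–Schmidt condensation in which only 2 can enolise and only 4 is an aldehyde; E1cB dehydration gives the E-enone, and MOM ethers and the aryl iodide are inert to hydroxide.

Step 4
Reactants: 5 the chalcone of step 3
Product: 7 5-hydroxy-2-(4-hydroxy-3-iodophenyl)-7-methoxy-4H-chromen-4-one, via bis-MOM iodoflavone 6 (not isolated)
Conditions: I2 (10 mol %), DMSO, 120 °C; then MeOH, p-TsOH·H2O, 60 °C, same flask; poured into aq Na2S2O3
Reagents that add atoms: none
Why: The iodine/DMSO oxidative cyclisation of a 2'-hydroxychalcone (oxa-Michael closure, alpha-iodination, loss of HI, reoxidation of HI by DMSO) builds the chromone, and the acid stage completes by acetal methanolysis the MOM loss that the hot medium already begins, so a partly deprotected mixture converges on one compound.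

Step 5
Reactants: 7 5-hydroxy-2-(4-hydroxy-3-iodophenyl)-7-methoxy-4H-chromen-4-one
Product: 8 2-(4-acetoxy-3-iodophenyl)-7-methoxy-4-oxo-4H-chromen-5-yl acetate
Conditions: Ac2O (excess), pyridine, DMAP (cat.), rt → 40 °C
Reagents that add atoms: acetic anhydride, CC(=O)OC(C)=O
Why: DMAP-catalysed O-acetylation with excess anhydride also acylates the chelated 5-OH, giving one kind of protecting group on both phenols, better solubility and the deactivated iodoaryl ring that step 11 relies on.

Step 6
Reactants: 9 4-vinylphenol
Product: 10 tert-butyldimethyl(4-vinylphenoxy)silane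
Conditions: TBSCl, imidazole, CH2Cl2, 0 °C → rt
Reagents that add atoms: tert-butyldimethylsilyl chloride (TBSCl), CC(C)(C)[Si](C)(C)Cl
Why: Imidazole-promoted silylation of the phenol curbs polymerisation of the styrene and removes the free phenol that could take acetyl groups from 8 in hot amine/DMF.

Step 7
Reactants: 8 2-(4-acetoxy-3-iodophenyl)-7-methoxy-4-oxo-4H-chromen-5-yl acetate; 10 tert-butyldimethyl(4-vinylphenoxy)silane
Product: 11 2-{4-acetoxy-3-[(E)-2-(4-{[tert-butyl(dimethyl)silyl]oxy}phenyl)ethenyl]phenyl}-7-methoxy-4-oxo-4H-chromen-5-yl acetate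
Conditions: Pd(OAc)2 (5 mol %), P(o-tol)3 (10 mol %), Et3N, dry DMF, 85 °C, dark
Reagents that add atoms: none
Why: In this Mizoroki–Heck reaction the aryl iodide adds oxidatively to zerovalent palladium formed from Pd(OAc)2, syn insertion at the unsubstituted alkene terminus and syn beta-hydride elimination give the E-stilbene, and a dry amine base leaves the aryl acetates and the silyl ether alone.

Step 8
Reactants: 11 the silyl-protected E-stilbene of step 7
Product: 12 2-{4-acetoxy-3-[(E)-2-(4-hydroxyphenyl)ethenyl]phenyl}-7-methoxy-4-oxo-4H-chromen-5-yl acetate (E-stilbene, free 4-hydroxyphenyl end)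
Conditions: KHF2, MeOH/THF, rt, dark
Reagents that add atoms: none
Why: Fluoride-mediated desilylation with the weakly acidic bifluoride cleaves aryl silyl ethers at room temperature and avoids the basic conditions under which aryl acetates are cleaved or migrate.

Step 9
Reactants: 13 2,4,6-trihydroxybenzaldehyde
Product: 14 2-hydroxy-4,6-bis(methoxymethoxy)benzaldehyde
Conditions: MOMCl (2.2 equiv), iPr2NEt, CH2Cl2, 0 °C
Reagents that add atoms: chloromethyl methyl ether (MOMCl), COCCl
Why: O-alkylation takes the para-OH and one of the two equivalent ortho-OH groups, and the last OH stays free because it is chelated to the aldehyde.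

Step 10
Reactants: 14 2-hydroxy-4,6-bis(methoxymethoxy)benzaldehyde
Product: 15 2-(hydroxymethyl)-3,5-bis(methoxymethoxy)phenol
Conditions: NaBH4, THF/MeOH, 0 °C; aq NaH2PO4/Na2HPO4 (pH 7) work-up; no silica gel, used the same day
Reagents that add atoms: none
Why: Borohydride reduction of an aryl aldehyde is clean at 0 °C, and the neutral work-up with immediate use avoids acid-triggered ionisation of this very electron-rich salicyl alcohol.

Step 11
Reactants: 15 2-(hydroxymethyl)-3,5-bis(methoxymethoxy)phenol; 12 the E-stilbene of step 8
Product: 17 2-{4-acetoxy-3-[(2S,3R)-2-(4-hydroxyphenyl)-5,7-bis(methoxymethoxy)-3,4-dihydro-2H-chromen-3-yl]phenyl}-7-methoxy-4-oxo-4H-chromen-5-yl acetate (trans-2,3-diarylchroman), via ortho-quinone methide 16 (not isolated)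
Conditions: TRIP [3,3'-bis(2,4,6-triisopropylphenyl)-1,1'-binaphthyl-2,2'-diyl hydrogen phosphate] (10 mol %, its enantiomer chosen for the drawn configuration of 17), 4 Å MS, CH2Cl2/toluene (1:1), 0 °C; 15 (1.5 equiv) added slowly by syringe pump
Reagents that add atoms: none
Why: Proposed new method: the phosphoric acid dehydrates the 2,4,6-trioxygenated benzylic alcohol 15 to ortho-quinone methide 16 and then acts bifunctionally, its P–OH bound to the carbonyl oxygen of 16 and its P=O to the phenol of 12, so that the alkene carbon next to the acetoxyaryl ring (the terminus of a vinylogous phenol) attacks the methide CH2. The closest known reaction type is the chiral phosphoric acid-catalysed inverse-electron-demand oxa-Diels–Alder reaction of in situ generated ortho-quinone methides with hydroxystyrenes; not yet shown are a 1,2-diarylethene as the two-carbon partner and a methide with an unsubstituted CH2 terminus, which should offset each other because the small CH2 terminus leaves room for the extra aryl group and three oxygen donors let a weak acid ionise the primary alcohol. Ring C closes in a concerted, asynchronous (4+2) mode with C3–C4 formation ahead of O1–C2 formation (in the stepwise limit a 6-exo-trig attack of the ring A oxygen on the para-quinone methide carbon C2). The trans relation of C2 and C3 is carried over suprafacially from the E-alkene, and the absolute configuration of both centres, (2S,3R), is fixed by the alkene face that the triisopropylphenyl walls of the catalyst leave open to 16. Regioselectivity requires positive charge to build at C2, which the hydrogen-bonded para-hydroxyphenyl ring stabilises and the ring deactivated by its acetoxy and chromonyl groups does not, while chemoselectivity over self-condensation of nucleophilic ring A with 16 is secured by slow addition of 15, sieves and low temperature. MOM ethers, aryl acetates and the chromone are inert to this weak acid.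

Step 12
Reactants: 17 the trans-(2S,3R)-chroman of step 11
Product: 18 2-{4-acetoxy-3-[(2S,3R)-2-(4-acetoxyphenyl)-5,7-bis(methoxymethoxy)-3,4-dihydro-2H-chromen-3-yl]phenyl}-7-methoxy-4-oxo-4H-chromen-5-yl acetate
Conditions: Ac2O, pyridine, CH2Cl2, 0 °C → rt
Reagents that add atoms: acetic anhydride, CC(=O)OC(C)=O
Why: O-acetylation shields the ring B phenol from DDQ and makes C2–H a much poorer hydride donor than C4–H.

Step 13
Reactants: 18 the triacetate chroman of step 12
Product: 19 the 4-hydroxychroman (2S,3S,4-epimer mixture; C2 and C3 spatially unchanged, the C3 descriptor changes only through CIP priorities)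
Conditions: DDQ (1.5 equiv), CH2Cl2/aq NaH2PO4–Na2HPO4 (pH 7) (10:1), 0 °C
Reagents that add atoms: water, O
Why: DDQ benzylic oxidation by hydride abstraction, the reaction used to functionalise C4 of protected flavan-3-ols, should select C4–H because only it is conjugated with tri-oxygenated ring A, water captures the cation, and the new carbinol centre (expected mainly anti to the C3 aryl group) needs no control because step 14 removes it.

Step 14
Reactants: 19 the 4-hydroxychroman of step 13
Product: 20 2-{4-acetoxy-3-[(2S,3R)-2-(4-acetoxyphenyl)-5,7-bis(methoxymethoxy)-4-oxo-3,4-dihydro-2H-chromen-3-yl]phenyl}-7-methoxy-4-oxo-4H-chromen-5-yl acetate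
Conditions: Dess–Martin periodinane, pyridine, CH2Cl2, 0 °C → rt
Reagents that add atoms: none
Why: Dess–Martin oxidation of a secondary benzylic alcohol under pyridine buffering is neutral and fast, so C2 is untouched and C3, now alpha to the ketone, stays in its thermodynamically preferred trans arrangement.

Step 15
Reactants: 20 the protected flavanone–flavone of step 14
Product: 21 2-{3-[(2S,3R)-5,7-dihydroxy-2-(4-hydroxyphenyl)-4-oxo-3,4-dihydro-2H-chromen-3-yl]-4-hydroxyphenyl}-5-hydroxy-7-methoxy-4H-chromen-4-one (target)
Conditions: HCl (3 M in MeOH), THF, 40 °C, argon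
Reagents that add atoms: none
Why: Acid-catalysed acetal methanolysis (two MOM ethers) and transesterification (three aryl acetates) run side by side, so all five groups fall without any base that could open the flavanone at O1–C2, and C3 enolisation cannot harm the more stable trans isomer.

Compound list
1 | 2',6'-dihydroxy-4'-methoxyacetophenone | CC(=O)c1c(O)cc(OC)cc1O | starting material
2 | 2'-hydroxy-4'-methoxy-6'-(methoxymethoxy)acetophenone | CC(=O)c1c(O)cc(OC)cc1OCOC | intermediate
3 | 4-hydroxy-3-iodobenzaldehyde | O=Cc1ccc(O)c(I)c1 | starting material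
4 | 3-iodo-4-(methoxymethoxy)benzaldehyde | O=Cc1ccc(OCOC)c(I)c1 | intermediate
5 | (E)-1-[2-hydroxy-4-methoxy-6-(methoxymethoxy)phenyl]-3-[3-iodo-4-(methoxymethoxy)phenyl]prop-2-en-1-one | COCOc1ccc(/C=C/C(=O)c2c(O)cc(OC)cc2OCOC)cc1I | intermediate
6 | 2-[3-iodo-4-(methoxymethoxy)phenyl]-7-methoxy-5-(methoxymethoxy)-4H-chromen-4-one | COCOc1ccc(-c2cc(=O)c3c(OCOC)cc(OC)cc3o2)cc1I | intermediate
7 | 5-hydroxy-2-(4-hydroxy-3-iodophenyl)-7-methoxy-4H-chromen-4-one | COc1cc(O)c2c(=O)cc(-c3ccc(O)c(I)c3)oc2c1 | intermediate
8 | 2-(4-acetoxy-3-iodophenyl)-7-methoxy-4-oxo-4H-chromen-5-yl acetate | COc1cc(OC(C)=O)c2c(=O)cc(-c3ccc(OC(C)=O)c(I)c3)oc2c1 | intermediate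
9 | 4-vinylphenol | C=Cc1ccc(O)cc1 | starting material
10 | tert-butyldimethyl(4-vinylphenoxy)silane | C=Cc1ccc(O[Si](C)(C)C(C)(C)C)cc1 | intermediate
11 | E-stilbene, silyl ether, flavone diacetate | COc1cc(OC(C)=O)c2c(=O)cc(-c3ccc(OC(C)=O)c(/C=C/c4ccc(O[Si](C)(C)C(C)(C)C)cc4)c3)oc2c1 | intermediate
12 | E-stilbene, free 4-hydroxyphenyl end, flavone diacetate | COc1cc(OC(C)=O)c2c(=O)cc(-c3ccc(OC(C)=O)c(/C=C/c4ccc(O)cc4)c3)oc2c1 | intermediate
13 | 2,4,6-trihydroxybenzaldehyde | O=Cc1c(O)cc(O)cc1O | starting material
14 | 2-hydroxy-4,6-bis(methoxymethoxy)benzaldehyde | O=Cc1c(O)cc(OCOC)cc1OCOC | intermediate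
15 | 2-(hydroxymethyl)-3,5-bis(methoxymethoxy)phenol | OCc1c(O)cc(OCOC)cc1OCOC | intermediate
16 | 3,5-bis(methoxymethoxy)-6-methylidenecyclohexa-2,4-dien-1-one | C=C1C(=O)C=C(OCOC)C=C1OCOC | intermediate
17 | trans-(2S,3R)-2,3-diarylchroman, free ring B phenol | COc1cc(OC(C)=O)c2c(=O)cc(-c3ccc(OC(C)=O)c([C@H]4Cc5c(OCOC)cc(OCOC)cc5O[C@@H]4c4ccc(O)cc4)c3)oc2c1 | intermediate
18 | trans-(2S,3R)-2,3-diarylchroman triacetate | COc1cc(OC(C)=O)c2c(=O)cc(-c3ccc(OC(C)=O)c([C@H]4Cc5c(OCOC)cc(OCOC)cc5O[C@@H]4c4ccc(OC(C)=O)cc4)c3)oc2c1 | intermediate
19 | (2S,3S)-4-hydroxychroman triacetate, C4 epimers | COc1cc(OC(C)=O)c2c(=O)cc(-c3ccc(OC(C)=O)c([C@H]4C(O)c5c(OCOC)cc(OCOC)cc5O[C@@H]4c4ccc(OC(C)=O)cc4)c3)oc2c1 | intermediate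
20 | (2S,3R)-chroman-4-one triacetate bis-MOM ether | COc1cc(OC(C)=O)c2c(=O)cc(-c3ccc(OC(C)=O)c([C@H]4C(=O)c5c(OCOC)cc(OCOC)cc5O[C@@H]4c4ccc(OC(C)=O)cc4)c3)oc2c1 | intermediate
21 | CNP0361110.2, (2S,3R) | COc1cc(O)c2c(=O)cc(-c3ccc(O)c([C@H]4C(=O)c5c(O)cc(O)cc5O[C@@H]4c4ccc(O)cc4)c3)oc2c1 | target

Total step count: 15
Longest linear sequence: 11 steps (1 → 2 → 5 → 7 → 8 → 11 → 12 → 17 → 18 → 19 → 20 → 21)

Steps most likely to fail

**Step 11.** The hindered 1,2-disubstituted alkene may add too slowly, so that the methide is consumed by self-condensation with ring A. Facial discrimination may also be weak, because the hydrogen-bond anchor lies far from the reacting carbons.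

The fallback uses known chemistry only and gives up catalyst control. It sets out from 12 and 15, which are heated without acid in toluene at about 100 °C. This is the classical thermal dehydration of a salicyl alcohol to its ortho-quinone methide, followed by hetero-Diels–Alder capture by a styrene-type alkene. The E geometry still guarantees the trans ring. The reaction should give 17 together with its mirror image, the (2R,3S)-chroman F1. The racemate is split by preparative chromatography on a polysaccharide chiral stationary phase, and the route is rejoined at 17.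

**Step 13.** The C4 cation may lose the C3 proton, or the 4-ol may re-ionise and dehydrate. Either path leads to a 2H-chromene that DDQ aromatises further, with loss of both stereocentres.

The fallback sets out from 18 and reaches the ketone level by two hydride abstractions, without ever forming a free alcohol. DDQ in homogeneous CH2Cl2/MeOH, with a far higher nucleophile concentration, should give the isolable 4-methoxychroman F2. A second DDQ treatment in wet CH2Cl2 follows the mechanism of oxidative cleavage of electron-rich benzylic ethers: hydride abstraction from C4–H, a hemiketal, then loss of methanol. Any enol ether formed by proton loss hydrolyses to the same ketone. The route is rejoined at 20, and compound 19 and the Dess–Martin step are left out.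

**Step 15.** The hindered acetate next to C3 may solvolyse slowly and prolong the acid exposure. Configuration could then erode through reversible opening of the O1–C2 bond, and freed formaldehyde equivalents could alkylate ring A.

The fallback sets out from 20 and replaces the single global acidolysis by two orthogonal stages. First, NH4OAc in MeOH/THF/water at room temperature removes the three aryl acetates under near-neutral conditions and should give the triphenol bis-MOM flavanone F3. Second, dilute methanolic HCl at room temperature needs to cleave only the two MOM acetals. The route is rejoined at 21.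

Further compounds
F1 | step 11 | (2R,3S) enantiomer of chroman 17 | COc1cc(OC(C)=O)c2c(=O)cc(-c3ccc(OC(C)=O)c([C@@H]4Cc5c(OCOC)cc(OCOC)cc5O[C@H]4c4ccc(O)cc4)c3)oc2c1
F2 | step 13 | 4-methoxy derivative of chroman 18 (C2 and C3 as in 18, C4 epimers) | COc1cc(OC(C)=O)c2c(=O)cc(-c3ccc(OC(C)=O)c([C@H]4C(OC)c5c(OCOC)cc(OCOC)cc5O[C@@H]4c4ccc(OC(C)=O)cc4)c3)oc2c1
F3 | step 15 | (2S,3R)-flavanone–flavone with free 5-, 4'- and ring B phenols and 5,7-bis-MOM ring A | COc1cc(O)c2c(=O)cc(-c3ccc(O)c([C@H]4C(=O)c5c(OCOC)cc(OCOC)cc5O[C@@H]4c4ccc(O)cc4)c3)oc2c1
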